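## Retrosynthetic overview

1. Numbering: chain C1 (OCH2) to C10 (alkylidene CH); C11, C12, C13 are C-3, C-4, C-5 of the lactone. The γ-lactone is the only ring and is closed last.
2. Lactone: the C11 carboxyl oxygen (carried as a tert-butyl ester) opens a (12S,13S)-12,13-epoxide at the allylic C13 with inversion and frees the C12 hydroxyl. This mirrors the presumed biosynthesis (12,13-epoxide attacked by the C11 carboxylate).
3. Epoxide, made in the same flask: the C12–C13 bond and both stereocentres come from a chiral allylic sulfonium ylide (C12) and 3-methylbut-2-enal (C13–C15).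
4. Ylide precursor: a (Z)-2-(bromomethyl)enoate from the Morita–Baylis–Hillman adduct of a C1–C10 aldehyde with tert-butyl acrylate (C10–C11 bond; fixes the E-alkylidene).
5. C1–C10 aldehyde: Claisen rearrangement (C8–C9 bond, 6E alkene) of the isopropenyl carbinol derived from the 6,7-epoxide of neryl (E)-3-methylpent-2-enoate, itself from nerol and (E)-3-methylpent-2-enoic acid.

Assumption: (E)-3-methylpent-2-enoic acid 2 and (1S,4S,5S)-isothiocineole 13 are bought as catalogue compounds (13 is otherwise one step from (S)-limonene, sulfur and γ-terpinene, and is recovered after step 8).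

Assumption: sulfide 13 is taken to give the (S,S)-epoxide (ylide substituent away from the gem-dimethyl group, aldehyde approaching from the bridgehead C–H side); this sense rests on a model and was not checked against data, and if it is opposite the (1R,4R,5R) antipode is used with no other change.

## Route

Step 1
Reactants: 1 nerol [(2Z)-3,7-dimethylocta-2,6-dien-1-ol]; 2 (2E)-3-methylpent-2-enoic acid
Product: 3 (2Z)-3,7-dimethylocta-2,6-dien-1-yl (2E)-3-methylpent-2-enoate
Conditions: DCC, DMAP (cat.), CH2Cl2, 0 °C → rt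
Reagents that add atoms: none
Why: Steglich esterification acylates the primary allylic alcohol under neutral conditions that leave both alkene geometries untouched, and the ester then serves as its own protecting group for the rest of the route.

Step 2
Reactants: 3 (2Z)-3,7-dimethylocta-2,6-dien-1-yl (2E)-3-methylpent-2-enoate
Product: 4 (2Z)-5-(3,3-dimethyloxiran-2-yl)-3-methylpent-2-en-1-yl (2E)-3-methylpent-2-enoate (racemic)
Conditions: mCPBA (1.05 equiv), CH2Cl2, −20 → 0 °C
Reagents that add atoms: mCPBA (3-chloroperoxybenzoic acid) O=C(OO)c1cccc(Cl)c1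
Why: Prilezhaev epoxidation picks the electron-rich distal 6,7-alkene because the 2,3-alkene is deactivated by the allylic acyloxy group and the enoate alkene is electron-poor; the racemic stereocentre is destroyed in step 4.

Step 3
Reactants: 4 (2Z)-5-(3,3-dimethyloxiran-2-yl)-3-methylpent-2-en-1-yl (2E)-3-methylpent-2-enoate (racemic)
Product: 6 (2Z)-6-hydroxy-3,7-dimethylocta-2,7-dien-1-yl (2E)-3-methylpent-2-enoate (racemic), via trimethylsilyl ether 5 (not isolated)
Conditions: TMSOTf (1.2 equiv), DBU (1.3 equiv), toluene, −78 °C → rt; then 1 M HCl, THF, 0 °C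
Reagents that add atoms: none
Why: Noyori-type silyl triflate/amidine isomerisation of an epoxide to an allylic alcohol: O-silylation opens the epoxide at the tertiary carbon, DBU removes a methyl proton to give only the isopropenyl carbinol silyl ether, and dilute acid removes the silyl group.

Step 4
Reactants: 6 (2Z)-6-hydroxy-3,7-dimethylocta-2,7-dien-1-yl (2E)-3-methylpent-2-enoate (racemic); 7 ethyl vinyl ether
Product: 9 (2Z,6E)-3,7-dimethyl-10-oxodeca-2,6-dien-1-yl (2E)-3-methylpent-2-enoate, via allyl vinyl ether 8 (not isolated)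
Conditions: 7 (excess), Hg(OAc)2 (10 mol%), reflux; concentrate; toluene, 150 °C, sealed tube
Reagents that add atoms: none
Why: Hg(OAc)2-catalysed transvinylation followed by Claisen rearrangement through a chair transition state with the carbinol substituent equatorial gives the (E)-trisubstituted 6,7-alkene and the two-carbon-longer aldehyde.

Step 5
Reactants: 9 (2Z,6E)-3,7-dimethyl-10-oxodeca-2,6-dien-1-yl (2E)-3-methylpent-2-enoate; 10 tert-butyl acrylate
Product: 11 tert-butyl (6E,10Z)-3-hydroxy-6,10-dimethyl-2-methylidene-12-{[(2E)-3-methylpent-2-enoyl]oxy}dodeca-6,10-dienoate (racemic)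
Conditions: 10 (3 equiv), DABCO (1.0 equiv), 1,4-dioxane–H2O (1:1), rt, 72 h
Reagents that add atoms: none
Why: Morita–Baylis–Hillman reaction of an unhindered aliphatic aldehyde, accelerated in aqueous dioxane, forms the C10–C11 bond; the racemic carbinol is removed in step 6.

Step 6
Reactants: 11 tert-butyl (6E,10Z)-3-hydroxy-6,10-dimethyl-2-methylidene-12-{[(2E)-3-methylpent-2-enoyl]oxy}dodeca-6,10-dienoate (racemic)
Product: 12 tert-butyl (2Z,6E,10Z)-2-(bromomethyl)-6,10-dimethyl-12-{[(2E)-3-methylpent-2-enoyl]oxy}dodeca-2,6,10-trienoate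
Conditions: NBS (1.3 equiv), Me2S (1.5 equiv), CH2Cl2, 0 °C; then 11, 0 °C → rt
Reagents that add atoms: N-bromosuccinimide BrN1C(=O)CCC1=O
Why: Corey–Kim-type activation of the Baylis–Hillman alcohol with SN2′ bromide delivery gives the favoured (Z)-2-(bromomethyl)enoate, which places the chain trans to the ester, the E-alkylidene geometry of the target.

Step 7
Reactants: 12 tert-butyl (2Z,6E,10Z)-2-(bromomethyl)-6,10-dimethyl-12-{[(2E)-3-methylpent-2-enoyl]oxy}dodeca-2,6,10-trienoate; 13 (1S,4S,5S)-isothiocineole [(1S,4S,5S)-4,7,7-trimethyl-6-thiabicyclo[3.2.1]octane]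
Product: 14 (1S,4S,5S,6S)-6-[(2Z,6E,10Z)-2-(tert-butoxycarbonyl)-6,10-dimethyl-12-{[(2E)-3-methylpent-2-enoyl]oxy}dodeca-2,6,10-trien-1-yl]-4,7,7-trimethyl-6-thiabicyclo[3.2.1]octan-6-ium tetrafluoroborate
Conditions: 13 (1.5 equiv), NaBF4 (3 equiv), CH2Cl2–H2O (1:1), rt, 48 h; pentane trituration
Reagents that add atoms: sodium tetrafluoroborate [Na+].F[B-](F)(F)F
Why: SN2 S-alkylation of the bicyclic sulfide on its exposed exo lone pair by the activated allylic bromide, driven by bromide-to-tetrafluoroborate exchange in the two-phase system, gives one sulfonium diastereomer (any SN2′ isomer reverts to the conjugated primary salt).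

Step 8
Reactants: 14 the sulfonium tetrafluoroborate from step 7; 15 3-methylbut-2-enal (prenal)
Product: 18 (2Z,6E,10E)-10-[(4S,5R)-4-hydroxy-5-(2-methylprop-1-en-1-yl)-2-oxooxolan-3-ylidene]-3,7-dimethyldeca-2,6-dien-1-yl (2E)-3-methylpent-2-enoate (target), via sulfonium ylide 16 (not isolated), via epoxy ester 17 (not isolated)
Conditions: 15 (2 equiv), phosphazene base P2-Et (1.05 equiv), CH2Cl2, −78 °C, 2 h; then CSA (0.3 equiv), −78 → 0 °C
Reagents that add atoms: none
Why: Proposed new method: deprotonation of 14 gives a semi-stabilised allylic sulfonium ylide held away from the gem-dimethyl group of the sulfide, so prenal adds 1,2 on the bridgehead C–H side and the adduct closes to the trans (12S,13S)-vinyl epoxide with release of 13 (closest known type: chiral-sulfide-mediated Corey–Chaykovsky epoxidation of enals with allylic sulfonium salts); on acidification the ester carbonyl oxygen opens the protonated epoxide 5-endo at C13, the only carbon that can carry allylic positive charge, with inversion (C13 becomes R, C12 stays S) and the tert-butyl group leaves as isobutene (closest known types: acid-promoted lactonisation of epoxides from 2-(sulfoniomethyl)acrylate ylides, and tert-butyl ester or carbonate openings of epoxides), which reproduces the presumed biogenetic carboxylate attack on a 12,13-epoxide.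

## Compound list

1 | nerol, (2Z)-3,7-dimethylocta-2,6-dien-1-ol | CC(C)=CCC/C(C)=C\CO | starting material
2 | (2E)-3-methylpent-2-enoic acid | CC/C(C)=C/C(=O)O | starting material
3 | (2Z)-3,7-dimethylocta-2,6-dien-1-yl (2E)-3-methylpent-2-enoate | CC/C(C)=C/C(=O)OC/C=C(/C)CCC=C(C)C | intermediate
4 | (2Z)-5-(3,3-dimethyloxiran-2-yl)-3-methylpent-2-en-1-yl (2E)-3-methylpent-2-enoate, racemic | CC/C(C)=C/C(=O)OC/C=C(/C)CCC1OC1(C)C | intermediate
5 | (2Z)-3,7-dimethyl-6-[(trimethylsilyl)oxy]octa-2,7-dien-1-yl (2E)-3-methylpent-2-enoate, racemic, not isolated | CC/C(C)=C/C(=O)OC/C=C(/C)CCC(O[Si](C)(C)C)C(C)=C | intermediate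
6 | (2Z)-6-hydroxy-3,7-dimethylocta-2,7-dien-1-yl (2E)-3-methylpent-2-enoate, racemic | CC/C(C)=C/C(=O)OC/C=C(/C)CCC(O)C(C)=C | intermediate
7 | ethyl vinyl ether | C=COCC | starting material
8 | (2Z)-6-(ethenyloxy)-3,7-dimethylocta-2,7-dien-1-yl (2E)-3-methylpent-2-enoate, racemic, not isolated | CC/C(C)=C/C(=O)OC/C=C(/C)CCC(OC=C)C(C)=C | intermediate
9 | (2Z,6E)-3,7-dimethyl-10-oxodeca-2,6-dien-1-yl (2E)-3-methylpent-2-enoate | CC/C(C)=C/C(=O)OC/C=C(/C)CC/C=C(\C)CCC=O | intermediate
10 | tert-butyl acrylate | C=CC(=O)OC(C)(C)C | starting material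
11 | tert-butyl (6E,10Z)-3-hydroxy-6,10-dimethyl-2-methylidene-12-{[(2E)-3-methylpent-2-enoyl]oxy}dodeca-6,10-dienoate, racemic | CC/C(C)=C/C(=O)OC/C=C(/C)CC/C=C(\C)CCC(O)C(=C)C(=O)OC(C)(C)C | intermediate
12 | tert-butyl (2Z,6E,10Z)-2-(bromomethyl)-6,10-dimethyl-12-{[(2E)-3-methylpent-2-enoyl]oxy}dodeca-2,6,10-trienoate | CC/C(C)=C/C(=O)OC/C=C(/C)CC/C=C(\C)CC/C=C(\CBr)C(=O)OC(C)(C)C | intermediate
13 | (1S,4S,5S)-isothiocineole, (1S,4S,5S)-4,7,7-trimethyl-6-thiabicyclo[3.2.1]octane | C[C@H]1CC[C@H]2C[C@@H]1SC2(C)C | starting material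
14 | (1S,4S,5S,6S)-6-[(2Z,6E,10Z)-2-(tert-butoxycarbonyl)-6,10-dimethyl-12-{[(2E)-3-methylpent-2-enoyl]oxy}dodeca-2,6,10-trien-1-yl]-4,7,7-trimethyl-6-thiabicyclo[3.2.1]octan-6-ium tetrafluoroborate | C[C@H]1CC[C@H]2C[C@@H]1[S@+](C/C(=C\CC/C(C)=C/CC/C(C)=C\COC(=O)/C=C(\C)CC)C(=O)OC(C)(C)C)C2(C)C.F[B-](F)(F)F | intermediate
15 | 3-methylbut-2-enal (prenal) | CC(C)=CC=O | starting material
16 | sulfonium ylide of 14 (carbanion on the S-bound allylic carbon), not isolated | C[C@H]1CC[C@H]2C[C@@H]1[S@+]([CH-]/C(=C\CC/C(C)=C/CC/C(C)=C\COC(=O)/C=C(\C)CC)C(=O)OC(C)(C)C)C2(C)C | intermediate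
17 | tert-butyl (2E,6E,10Z)-6,10-dimethyl-12-{[(2E)-3-methylpent-2-enoyl]oxy}-2-[(2S,3S)-3-(2-methylprop-1-en-1-yl)oxiran-2-yl]dodeca-2,6,10-trienoate, not isolated | CC/C(C)=C/C(=O)OC/C=C(/C)CC/C=C(\C)CC/C=C(/C(=O)OC(C)(C)C)[C@@H]1O[C@H]1C=C(C)C | intermediate
18 | (2Z,6E,10E)-10-[(4S,5R)-4-hydroxy-5-(2-methylprop-1-en-1-yl)-2-oxooxolan-3-ylidene]-3,7-dimethyldeca-2,6-dien-1-yl (2E)-3-methylpent-2-enoate | CC/C(C)=C/C(=O)OC/C=C(/C)CC/C=C(\C)CC/C=C1/C(=O)O[C@H](C=C(C)C)[C@H]1O | target

## Step count and risks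

Total steps: 8. Longest linear sequence: 8 (1 → 3 → 4 → 6 → 9 → 11 → 12 → 14 → 18).

Steps most likely to fail: 8, 5 and 3.

Step 8 carries most of the risk: the ester-bearing allylic ylide may self-react in Michael fashion, the facial sense or trans selectivity may be poor, and acid may ionise the vinyl epoxide or the neryl ester. The fallback moves the same ring construction to the smallest substrate and attaches the chain afterwards by cross-metathesis. It sets out from 13 and 15 (with commercial tert-butyl 2-(bromomethyl)acrylate) and from 9, and comes back at 18. The bromoacrylate is S-alkylated onto 13 (NaBF4, CH2Cl2–H2O) to give the parent sulfonium tetrafluoroborate F1. Base P2-Et and 15 at −78 °C give, through the sulfonium ylide F2, the vinyl epoxide tert-butyl 2-[(2S,3S)-3-(2-methylprop-1-en-1-yl)oxiran-2-yl]prop-2-enoate F3. CSA converts this into the α-methylene hydroxy lactone (4S,5R)-4-hydroxy-3-methylidene-5-(2-methylprop-1-en-1-yl)oxolan-2-one F4. Separately 9 is methylenated (Ph3P=CH2, THF, −78 → 0 °C) to the terminal alkene (2Z,6E)-3,7-dimethylundeca-2,6,10-trien-1-yl (2E)-3-methylpent-2-enoate F5. Cross-metathesis of F4 with F5 (second-generation Hoveyda–Grubbs catalyst, 2,6-dichloro-1,4-benzoquinone, CH2Cl2, 40 °C) gives the E-alkylidene lactone 18; the trisubstituted alkenes are expected to be spectators.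

Step 5 may be slow or low-yielding because tert-butyl acrylate is a sluggish Baylis–Hillman partner for an enolisable aldehyde. The fallback replaces the amine-catalysed coupling by a stoichiometric masked-acrylate aldol. It sets out from 9 and 10 and comes back at 11. Dimethylamine adds to 10 to give tert-butyl 3-(dimethylamino)propanoate F6. Its lithium enolate (LiN(iPr)2, THF, −78 °C) adds to 9 to give the aldol adduct tert-butyl 2-[(dimethylamino)methyl]-3-hydroxy ester F7. MeI quaternises it to the trimethylammonium iodide F8, and DBU eliminates trimethylamine to give 11.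

Step 3 may suffer from cation-derived side products (hydride shift to a ketone, attack by the 2,3-alkene) or from damage to the enoate. The fallback builds the carbinol by C–C bond formation instead of isomerisation. It sets out from 4 and comes back at 6. Periodic acid (H5IO6, THF–H2O, 0 °C) cleaves the epoxide to the aldehyde (2Z)-3-methyl-6-oxohex-2-en-1-yl (2E)-3-methylpent-2-enoate F9. CH2=C(CH3)MgBr in THF at −78 °C then adds to the aldehyde only, leaving the hindered enoate, and gives 6.

## Further compounds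

F1 | step 8 | (1S,4S,5S,6S)-6-[2-(tert-butoxycarbonyl)prop-2-en-1-yl]-4,7,7-trimethyl-6-thiabicyclo[3.2.1]octan-6-ium tetrafluoroborate | C[C@H]1CC[C@H]2C[C@@H]1[S@+](CC(=C)C(=O)OC(C)(C)C)C2(C)C.F[B-](F)(F)F
F2 | step 8 | sulfonium ylide of F1 | C[C@H]1CC[C@H]2C[C@@H]1[S@+]([CH-]C(=C)C(=O)OC(C)(C)C)C2(C)C
F3 | step 8 | tert-butyl 2-[(2S,3S)-3-(2-methylprop-1-en-1-yl)oxiran-2-yl]prop-2-enoate | C=C(C(=O)OC(C)(C)C)[C@@H]1O[C@H]1C=C(C)C
F4 | step 8 | (4S,5R)-4-hydroxy-3-methylidene-5-(2-methylprop-1-en-1-yl)oxolan-2-one | C=C1C(=O)O[C@H](C=C(C)C)[C@H]1O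
F5 | step 8 | (2Z,6E)-3,7-dimethylundeca-2,6,10-trien-1-yl (2E)-3-methylpent-2-enoate | CC/C(C)=C/C(=O)OC/C=C(/C)CC/C=C(\C)CCC=C
F6 | step 5 | tert-butyl 3-(dimethylamino)propanoate | CN(C)CCC(=O)OC(C)(C)C
F7 | step 5 | tert-butyl (6E,10Z)-2-[(dimethylamino)methyl]-3-hydroxy-6,10-dimethyl-12-{[(2E)-3-methylpent-2-enoyl]oxy}dodeca-6,10-dienoate, diastereomer mixture | CC/C(C)=C/C(=O)OC/C=C(/C)CC/C=C(\C)CCC(O)C(CN(C)C)C(=O)OC(C)(C)C
F8 | step 5 | trimethylammonium iodide of F7 | CC/C(C)=C/C(=O)OC/C=C(/C)CC/C=C(\C)CCC(O)C(C[N+](C)(C)C)C(=O)OC(C)(C)C.[I-]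
F9 | step 3 | (2Z)-3-methyl-6-oxohex-2-en-1-yl (2E)-3-methylpent-2-enoate | CC/C(C)=C/C(=O)OC/C=C(/C)CCC=O
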